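## Analysis of the target

The target is the C40 carotenoid (4S,5S,6S,5′S,6′S)-4-hydroxy-5,6,5′,6′-tetrahydro-β,β-caroten-4′-one: an all-E nonaene chain with four methyl branches (C7 to C7′) between two saturated trimethylcyclohexane end groups. Carotenoid locants are used throughout: in each ring C1 is the gem-dimethyl carbon, C2 and C3 are methylenes, C4 is the oxygenated carbon, C5 carries the secondary methyl group, C6 carries the chain and C7 is the first chain carbon; unprimed locants belong to the hydroxy end (ring A), primed ones to the keto end (ring B). The rings differ only at C4 (secondary alcohol in ring A, ketone in ring B), and the C5/C6 pairs are trans and of the same absolute configuration in both, so one chiral C10 building block can serve both ends. In ring A the hydroxyl is trans to the C5 methyl group, all three substituents are equatorial, and C4 can therefore be derived from C5/C6 by axial hydride delivery. Sensitive elements are the polyene (light, oxygen, acid, E/Z drift) and C5′, which is α to the ketone; with C4′ trigonal an axial C6′ substituent has only one syn-axial hydrogen, so the trans arrangement is not clearly favoured at the ketone stage and cannot be left to a base. The difficulty is twofold: C5 and C6 lie between a quaternary carbon and the oxygenated carbon, with no function on C6 except the chain, and two almost identical ends must be joined to a symmetric polyene without scrambling. The strategy rests on one feature of ring B: with C7 raised to an ester, the C4 ketone and C7 form a 1,4-dicarbonyl pair, and the C4–C5 bond links a carbonyl carbon to the β-carbon of a C5=C6 acrylate. Both carbons are electrophilic, so this bond calls for polarity inversion at C4, and closing it that way makes the ring and both stereocentres in one catalytic step.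

## Retrosynthetic reasoning

Target 23 is traced back to its doubly protected form 22 (C4 triethylsilyl ether, C4′ ethylene ketal). Both groups leave in one mild acid treatment, so the polyene meets acid only once, at the end.

The chain of 22 is cut at the two disubstituted double bonds C7=C8 and C7′=C8′. These cuts separate the whole stereochemical problem (two C10 rings) from the polyene, which then is the commercial C20 dialdehyde 20 and never has to be built. The rings carry the sulfone (19 for ring A, 15 for ring B) and 20 the carbonyl groups, because a ring CH2 sulfone has no β-leaving group and the Julia–Kocienski olefination gives E-disubstituted alkenes directly. Used one after the other (15 in deficiency to give aldehyde 21, then 19), the two sulfones differentiate the ends of the symmetric partner.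

Both sulfones go back to one sulfide, 14, by functional-group changes only. Oxidation gives 15; ketal hydrolysis to 16, hydride reduction to 17 (which sets C4 from the existing C5/C6 pair), oxidation to 18 and silylation give 19. Sulfide 14 comes from alcohol 12 and thiol 13, and 12 from ketal ester 11 by reduction.

Ketal 11 comes from keto ester 10, and the ketalization has a second task beside protection. In the ketone 10 the cis C5 epimer is not clearly less stable than the trans isomer (axial ester at C6 next to a trigonal C4). In the ketal an axial ester would meet the axial ketal oxygen and an axial C5 methyl would meet the axial C1 methyl. The acid-catalysed, reversible ketalization is therefore the place where C5 is secured as trans, and a base equilibration of 10 is deliberately left out.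

Keto ester 10 is cut at C4–C5, not at a bond to the quaternary C1 and not at C5–C6. This cut exposes the achiral, acyclic aldehyde 9, in which C4 is a formyl carbon and C5=C6 an ethylidene ester anchored through C6 to the quaternary carbon. The gain is the ring, the C4–C5 bond, both stereocentres and the 1,4-oxygen pattern from one carbene-catalysed step. The forward reaction has to invert the polarity of C4, close the six-membered ring in the endo sense and deliver the proton to C6 under control of the catalyst.

Aldehyde 9 loses C4 by retro-hydroformylation to diene ester 8, whose vinyl group on the quaternary carbon is the only alkene able to react. Ester 8 is the conjugated isomer of methyl ester 7 of acid 6. Acid 6 is the Ireland–Claisen product of ester 3 through its dienolate, a cut of the C1–C6 bond that also builds the quaternary carbon, and 3 comes from alcohol 1 and acid chloride 2.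

## Alternatives that were turned down

Alternative 1: Ring B is bought as 4,4-dimethylcyclohex-2-en-1-one (A1) and disconnected at C6–C7 and at C5–CH3. In the forward step the dienyl-9-BBN reagent A2 adds to A1 under [Rh(cod)Cl]2 and one enantiomer of BINAP, and the boron enolate, activated with n-BuLi, is methylated with CH3I to give the C15 ketone A3.
- For: the asymmetric conjugate alkenylation is an established reaction class with a predictable sense of induction. The ring costs nothing, and methylation anti to the new C6 substituent gives the trans pair kinetically. On precedent and on predictability of the ee this alternative is stronger than the chosen route.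
- Against: the β-carbon of A1 adjoins the quaternary carbon, which slows the insertion. The three-component enolate trapping is prone to proton exchange (methylation at C3, double methylation). A2 has to be made and handled as a sensitive borane. A silyloxy diene is carried through every later ring manipulation, including the differentiation of the ring A and ring B oxidation levels.
- Comparison: step count is similar. The chosen strategy offers ring, both stereocentres and the C4/C7 oxygen pattern in one catalytic step from a four-step acyclic precursor, without a stoichiometric organometallic reagent, and a C10 block that pairs with the commercial C20 dialdehyde, so no polyene exists before the last three steps.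

Alternative 2: Ring A is disconnected at C1–C6. Fe(acac)3 and PhSiH3 transfer a hydrogen atom to the 1,1-disubstituted alkene of the acyclic vinyl sulfone A4, and the tertiary C1 radical adds 6-exo to C6 to give the ring sulfone A5.
- For: radical formation of the quaternary centre is insensitive to crowding, a chair transition state places all substituents equatorial, and the sulfonyl handle at C7 is already present. The ring closure itself is more certain than in the chosen route.
- Against: the step creates only C6. C4 and C5 must be made beforehand in A4 by separate asymmetric chemistry, which costs several steps. The phenyl sulfone would need a reductive Julia elimination in the presence of a polyene, or an exchange of the sulfone. Ring B needs a further desilylation and oxidation.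
- Comparison: the chosen route sets its stereocentres catalytically in the ring-forming step and from an achiral precursor, at the price of an untested closure.

Alternative 3: Ring B is disconnected at C5–C6. The aldehyde A6 condenses with a chiral imidazolidinone, anodic one-electron oxidation of the enamine makes C6 electrophilic, and the tethered enolsilane carbon C5 attacks it to give the keto aldehyde A7.
- For: it uses the same 1,4-dicarbonyl logic with the polarity inverted on the other partner, and electricity is the oxidant.
- Against: the centre that must last, C6, ends up α to a formyl group in A7 and can be scrambled by the secondary amine catalyst. In the chosen route C6 sits α to a hindered ester. A6 needs a regio- and geometry-defined enolsilane beside a free aldehyde, and two oxidizable π systems must be told apart at the anode. This closure has no direct precedent either, so nothing is gained in certainty.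
- Comparison: C7 arrives as an aldehyde, but this is of use only if the chain is the nucleophile, which is not commercially available. The chosen strategy has the simpler precursor and the configurationally more robust product.

Key step: step 5

Assumption: the sense of induction of the aminoindanol triazolium catalysts in an endo closure is not established. The route is written with the catalyst antipode that furnishes (1S,6S)-10; both are equally accessible, and the first run shows which one that is.

## Route

Step 1
Reactants: 1 3-methylbut-2-en-1-ol; 2 (E)-but-2-enoyl chloride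
Product: 3 3-methylbut-2-en-1-yl (E)-but-2-enoate
Conditions: pyridine, DMAP (cat.), CH2Cl2, 0 °C → rt
Reagents that add atoms: none
Why: O-acylation of the primary allylic alcohol by the acid chloride with nucleophilic catalysis; pyridine keeps deconjugation through the vinylketene low, and a but-3-enoate by-product would give the same dienolate in step 2.

Step 2
Reactants: 3 3-methylbut-2-en-1-yl (E)-but-2-enoate
Product: 6 2-ethenyl-3,3-dimethylpent-4-enoic acid (racemic), via dienyl silyl ketene acetal 4 (not isolated), via trimethylsilyl ester 5 (not isolated)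
Conditions: LiN(i-Pr)2, THF/DMPU, −78 °C; Me3SiCl; −78 → 60 °C; 1 M HCl (aq)
Reagents that add atoms: none
Why: Ireland–Claisen rearrangement: γ-deprotonation gives the extended enolate, O-silylation gives 4, and the chair [3,3] shift joins the α-carbon to the dimethyl-substituted allyl terminus, which creates the quaternary carbon (later C1) and the C1–C6 bond; silyl ester 5 is cleaved on acidic work-up. The one stereocentre of 6 is racemic and is erased in step 3.

Step 3
Reactants: 6 2-ethenyl-3,3-dimethylpent-4-enoic acid
Product: 8 methyl (Z)-2-(2-methylbut-3-en-2-yl)but-2-enoate, via methyl 2-ethenyl-3,3-dimethylpent-4-enoate 7 (not isolated)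
Conditions: MeI, K2CO3, DMF, rt; then DBU, 70 °C
Reagents that add atoms: iodomethane, CI
Why: Carboxylate O-methylation (SN2), then a base-mediated prototropic shift through the extended enolate moves the vinyl group that carries the doubly activated C–H into conjugation; the other vinyl group cannot move because it sits on the quaternary carbon. The Z isomer, with the new methyl on the ester side and away from the tertiary alkyl group, should be the thermodynamic one.

Step 4
Reactants: 8 methyl (Z)-2-(2-methylbut-3-en-2-yl)but-2-enoate
Product: 9 methyl (Z)-2-(2-methyl-5-oxopentan-2-yl)but-2-enoate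
Conditions: Rh(acac)(CO)2 (cat.), Xantphos, CO/H2 (1:1, 10 bar), toluene, 70 °C
Reagents that add atoms: carbon monoxide, [C-]#[O+]
Why: Rhodium-catalysed hydroformylation: the monosubstituted vinyl group on a quaternary carbon can take the formyl group only at its terminus, and the trisubstituted conjugated alkene is inert under these conditions.

Step 5
Reactants: 9 methyl (Z)-2-(2-methyl-5-oxopentan-2-yl)but-2-enoate
Product: 10 methyl (1S,6S)-2,2,6-trimethyl-5-oxocyclohexane-1-carboxylate
Conditions: cis-2-(pentafluorophenyl)-5a,10b-dihydro-4H,6H-indeno[2,1-b][1,2,4]triazolo[4,3-d][1,4]oxazin-2-ium tetrafluoroborate (20 mol %, enantiomer giving the (1S,6S) keto ester), KN(SiMe3)2 (20 mol %), toluene, HN(SiMe3)2 removed in vacuo, then 9 (0.02 M), 23 → 40 °C; AcOH quench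
Reagents that add atoms: none
Why: Proposed new method: the free carbene adds to the formyl carbon C4 and proton transfer gives the Breslow intermediate, an acyl anion equivalent that attacks C5, the β-carbon of the tethered ethylidene ester; because the tether is anchored at the α-carbon C6, both alkene carbons enter the ring (6-endo-trig) and the ester enolate is exocyclic. The carbinol O–H at C4 then lies 1,3-diaxial to C6 and can hand its proton to C6 on the face from which C4 arrived, after which the alkoxide expels the carbene and leaves the γ-keto ester. The closest known reaction type is the enantioselective intramolecular Stetter reaction with aminoindanol-derived triazolium salts, established for exo closures and for α,β-disubstituted acceptors with internal diastereoselective protonation, but not for an endo closure. C5 is set by the alkene face that the chiral carbene opens to the acyl anion; C6, the centre that has to last, is set by the syn proton delivery and so inherits the same facial choice. Syn addition across the Z alkene places methyl and ester trans-diequatorial at once. The step needs conjugate addition to win over benzoin and aldol self-condensation: the gem-dimethyl group at C1 folds the chain towards the acceptor, the acceptor has no acidic neighbour, and the electron-poor N-pentafluorophenyl carbene is the type that tolerates enolizable aliphatic aldehydes. Removal of HN(SiMe3)2 keeps an external proton source from protonating the enolate unselectively, and the acidic quench avoids base-mediated scrambling of C5.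

Step 6
Reactants: 10 methyl (1S,6S)-2,2,6-trimethyl-5-oxocyclohexane-1-carboxylate
Product: 11 methyl (6S,7S)-6,8,8-trimethyl-1,4-dioxaspiro[4.5]decane-7-carboxylate
Conditions: ethylene glycol, p-TsOH·H2O (cat.), benzene, reflux, Dean–Stark
Reagents that add atoms: ethane-1,2-diol, OCCO
Why: Acid-catalysed ketalization of the C4 ketone; the conditions are reversible and allow C5 to equilibrate through the enol. In the ketal an axial C6 ester would clash with the axial ketal oxygen and an axial C5 methyl with the axial C1 methyl, so material epimeric at C5 should be funnelled into the trans isomer while C6, α only to the hindered ester, stays untouched.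

Step 7
Reactants: 11 methyl (6S,7S)-6,8,8-trimethyl-1,4-dioxaspiro[4.5]decane-7-carboxylate
Product: 12 [(6S,7S)-6,8,8-trimethyl-1,4-dioxaspiro[4.5]decan-7-yl]methanol
Conditions: LiAlH4, THF, 0 °C → 50 °C
Reagents that add atoms: none
Why: Hydride reduction of the hindered ester to the primary alcohol (C7 reaches the oxidation level needed for the sulfone); the ketal is inert and C6 is not enolized by the reagent.

Step 8
Reactants: 12 [(6S,7S)-6,8,8-trimethyl-1,4-dioxaspiro[4.5]decan-7-yl]methanol; 13 1-phenyl-1H-tetrazole-5-thiol
Product: 14 1-phenyl-5-({[(6S,7S)-6,8,8-trimethyl-1,4-dioxaspiro[4.5]decan-7-yl]methyl}sulfanyl)-1H-tetrazole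
Conditions: PPh3, DIAD, THF, 0 °C → rt
Reagents that add atoms: none
Why: Mitsunobu thioetherification: the acidic thiol is alkylated by the alkoxyphosphonium ion of the primary alcohol in an SN2 step at CH2, with no stereocentre involved.

Step 9
Reactants: 14 1-phenyl-5-({[(6S,7S)-6,8,8-trimethyl-1,4-dioxaspiro[4.5]decan-7-yl]methyl}sulfanyl)-1H-tetrazole
Product: 15 1-phenyl-5-({[(6S,7S)-6,8,8-trimethyl-1,4-dioxaspiro[4.5]decan-7-yl]methyl}sulfonyl)-1H-tetrazole
Conditions: (NH4)6Mo7O24·4H2O (cat.), 30% H2O2, EtOH, 0 °C → rt
Reagents that add atoms: hydrogen peroxide, OO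
Why: Molybdate-catalysed peroxide oxidation of the sulfide through the sulfoxide to the sulfone; ketal and tetrazole are not affected. This is the ring B coupling partner.

Step 10
Reactants: 14 1-phenyl-5-({[(6S,7S)-6,8,8-trimethyl-1,4-dioxaspiro[4.5]decan-7-yl]methyl}sulfanyl)-1H-tetrazole
Product: 16 (2S,3S)-2,4,4-trimethyl-3-{[(1-phenyl-1H-tetrazol-5-yl)sulfanyl]methyl}cyclohexan-1-one
Conditions: 1 M HCl (aq)/THF, 0 °C → rt, short reaction time
Reagents that add atoms: water, O
Why: Acid-catalysed hydrolysis of the dioxolane; ketal cleavage is much faster than acid-catalysed enolization, so the trans C5 centre secured in step 6 should survive if the ketone is taken on at once. The sulfide is used here rather than the sulfone so that the hydride in step 11 meets no heteroaryl sulfone.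

Step 11
Reactants: 16 (2S,3S)-2,4,4-trimethyl-3-{[(1-phenyl-1H-tetrazol-5-yl)sulfanyl]methyl}cyclohexan-1-one
Product: 17 (1S,2S,3S)-2,4,4-trimethyl-3-{[(1-phenyl-1H-tetrazol-5-yl)sulfanyl]methyl}cyclohexan-1-ol
Conditions: NaBH4, MeOH, −40 → 0 °C
Reagents that add atoms: none
Why: Borohydride reduction of a locked cyclohexanone: with the C5 methyl and the C6 substituent equatorial, the small hydride should attack axially from the face of the axial hydrogens at C2 and C6 and give the equatorial C4 alcohol, trans to the C5 methyl. This sets C4 by substrate control.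

Step 12
Reactants: 17 (1S,2S,3S)-2,4,4-trimethyl-3-{[(1-phenyl-1H-tetrazol-5-yl)sulfanyl]methyl}cyclohexan-1-ol
Product: 18 (1S,2S,3S)-2,4,4-trimethyl-3-{[(1-phenyl-1H-tetrazol-5-yl)sulfonyl]methyl}cyclohexan-1-ol
Conditions: (NH4)6Mo7O24·4H2O (cat.), 30% H2O2, EtOH, 0 °C → rt
Reagents that add atoms: hydrogen peroxide, OO
Why: The same sulfide-to-sulfone oxidation as in step 9; a free secondary alcohol is tolerated under these base-free conditions.

Step 13
Reactants: 18 (1S,2S,3S)-2,4,4-trimethyl-3-{[(1-phenyl-1H-tetrazol-5-yl)sulfonyl]methyl}cyclohexan-1-ol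
Product: 19 triethyl{[(1S,2S,3S)-2,4,4-trimethyl-3-{[(1-phenyl-1H-tetrazol-5-yl)sulfonyl]methyl}cyclohexyl]oxy}silane
Conditions: Et3SiCl, imidazole, DMAP (cat.), DMF, rt
Reagents that add atoms: chlorotriethylsilane, CC[Si](Cl)(CC)CC
Why: Silylation of the secondary alcohol; the triethylsilyl ether keeps an alkoxide out of the olefination and leaves in the final acid step together with the ketal. This is the ring A coupling partner.

Step 14
Reactants: 15 1-phenyl-5-({[(6S,7S)-6,8,8-trimethyl-1,4-dioxaspiro[4.5]decan-7-yl]methyl}sulfonyl)-1H-tetrazole; 20 crocetindial, (2E,4E,6E,8E,10E,12E,14E)-2,6,11,15-tetramethylhexadeca-2,4,6,8,10,12,14-heptaenedial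
Product: 21 (2E,4E,6E,8E,10E,12E,14E,16E)-2,6,11,15-tetramethyl-17-[(6S,7S)-6,8,8-trimethyl-1,4-dioxaspiro[4.5]decan-7-yl]heptadeca-2,4,6,8,10,12,14,16-octaenal
Conditions: 15, KN(SiMe3)2 (1.05 equiv), THF, −78 °C; transferred into 20 (3 equiv), THF, −60 °C → rt, dark, argon
Reagents that add atoms: none
Why: Julia–Kocienski olefination: the sulfonyl carbanion adds to one formyl group, the tetrazole migrates to the alkoxide (Smiles rearrangement), and loss of SO2 and the tetrazololate forms the C7′=C8′ double bond, expected E for a 1-phenyltetrazolyl sulfone. Excess dialdehyde and inverse addition should hold the reaction at mono-olefination, helped by the slightly lower electrophilicity of the aldehyde in 21; unreacted 20 is recovered.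

Step 15
Reactants: 19 triethyl{[(1S,2S,3S)-2,4,4-trimethyl-3-{[(1-phenyl-1H-tetrazol-5-yl)sulfonyl]methyl}cyclohexyl]oxy}silane; 21 the C30 aldehyde of step 14
Product: 22 (4S,5S,6S,5′S,6′S)-4′,4′-ethylenedioxy-4-(triethylsilyloxy)-5,6,5′,6′-tetrahydro-β,β-carotene (all-E; ring A silyl ether, ring B ethylene ketal)
Conditions: 19 (1.3 equiv), KN(SiMe3)2, THF, −78 °C; then 21, −78 °C → rt, dark, argon
Reagents that add atoms: none
Why: Second Julia–Kocienski olefination on the remaining aldehyde; it forms C7=C8 (E expected) and completes the C40 skeleton. Ketal and silyl ether are stable to the base, and neither partner has an enolizable carbonyl group.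

Step 16
Reactants: 22 the protected C40 compound of step 15
Product: 23 (4S,5S,6S,5′S,6′S)-4-hydroxy-5,6,5′,6′-tetrahydro-β,β-caroten-4′-one (CNP0107241.1, all-E)
Conditions: 0.5 M HCl (aq)/THF, 0 °C → rt, dark, argon; crystallization
Reagents that add atoms: water, O
Why: One acid hydrolysis removes the dioxolane and the triethylsilyl ether; neither ring oxygen is allylic, so the polyene should not ionize, and cold, short treatment protects C5′. Crystallization should deliver the all-E isomer.

## Compound list

1 | 3-methylbut-2-en-1-ol | CC(C)=CCO | starting material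
2 | (E)-but-2-enoyl chloride | C/C=C/C(=O)Cl | starting material
3 | 3-methylbut-2-en-1-yl (E)-but-2-enoate | C/C=C/C(=O)OCC=C(C)C | intermediate
4 | trimethyl({1-[(3-methylbut-2-en-1-yl)oxy]buta-1,3-dien-1-yl}oxy)silane (dienyl silyl ketene acetal, not isolated) | C=CC=C(OCC=C(C)C)O[Si](C)(C)C | intermediate
5 | trimethylsilyl 2-ethenyl-3,3-dimethylpent-4-enoate (racemic, not isolated) | C=CC(C(=O)O[Si](C)(C)C)C(C)(C)C=C | intermediate
6 | 2-ethenyl-3,3-dimethylpent-4-enoic acid (racemic) | C=CC(C(=O)O)C(C)(C)C=C | intermediate
7 | methyl 2-ethenyl-3,3-dimethylpent-4-enoate (racemic, not isolated) | C=CC(C(=O)OC)C(C)(C)C=C | intermediate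
8 | methyl (Z)-2-(2-methylbut-3-en-2-yl)but-2-enoate | C/C=C(\C(=O)OC)C(C)(C)C=C | intermediate
9 | methyl (Z)-2-(2-methyl-5-oxopentan-2-yl)but-2-enoate | C/C=C(\C(=O)OC)C(C)(C)CCC=O | intermediate
10 | methyl (1S,6S)-2,2,6-trimethyl-5-oxocyclohexane-1-carboxylate | COC(=O)[C@H]1[C@H](C)C(=O)CCC1(C)C | intermediate
11 | methyl (6S,7S)-6,8,8-trimethyl-1,4-dioxaspiro[4.5]decane-7-carboxylate | COC(=O)[C@H]1[C@H](C)C2(OCCO2)CCC1(C)C | intermediate
12 | [(6S,7S)-6,8,8-trimethyl-1,4-dioxaspiro[4.5]decan-7-yl]methanol | OC[C@H]1[C@H](C)C2(OCCO2)CCC1(C)C | intermediate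
13 | 1-phenyl-1H-tetrazole-5-thiol | Sc1nnnn1-c1ccccc1 | starting material
14 | 1-phenyl-5-({[(6S,7S)-6,8,8-trimethyl-1,4-dioxaspiro[4.5]decan-7-yl]methyl}sulfanyl)-1H-tetrazole | c1ccccc1-n1nnnc1SC[C@H]1[C@H](C)C2(OCCO2)CCC1(C)C | intermediate
15 | 1-phenyl-5-({[(6S,7S)-6,8,8-trimethyl-1,4-dioxaspiro[4.5]decan-7-yl]methyl}sulfonyl)-1H-tetrazole | O=S(=O)(c1nnnn1-c1ccccc1)C[C@H]1[C@H](C)C2(OCCO2)CCC1(C)C | intermediate
16 | (2S,3S)-2,4,4-trimethyl-3-{[(1-phenyl-1H-tetrazol-5-yl)sulfanyl]methyl}cyclohexan-1-one | c1ccccc1-n1nnnc1SC[C@H]1[C@H](C)C(=O)CCC1(C)C | intermediate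
17 | (1S,2S,3S)-2,4,4-trimethyl-3-{[(1-phenyl-1H-tetrazol-5-yl)sulfanyl]methyl}cyclohexan-1-ol | c1ccccc1-n1nnnc1SC[C@H]1[C@H](C)[C@@H](O)CCC1(C)C | intermediate
18 | (1S,2S,3S)-2,4,4-trimethyl-3-{[(1-phenyl-1H-tetrazol-5-yl)sulfonyl]methyl}cyclohexan-1-ol | O=S(=O)(c1nnnn1-c1ccccc1)C[C@H]1[C@H](C)[C@@H](O)CCC1(C)C | intermediate
19 | triethyl{[(1S,2S,3S)-2,4,4-trimethyl-3-{[(1-phenyl-1H-tetrazol-5-yl)sulfonyl]methyl}cyclohexyl]oxy}silane | O=S(=O)(c1nnnn1-c1ccccc1)C[C@H]1[C@H](C)[C@@H](O[Si](CC)(CC)CC)CCC1(C)C | intermediate
20 | crocetindial, (2E,4E,6E,8E,10E,12E,14E)-2,6,11,15-tetramethylhexadeca-2,4,6,8,10,12,14-heptaenedial | O=C/C(C)=C/C=C/C(C)=C/C=C/C=C(C)/C=C/C=C(C)/C=O | starting material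
21 | (2E,4E,6E,8E,10E,12E,14E,16E)-2,6,11,15-tetramethyl-17-[(6S,7S)-6,8,8-trimethyl-1,4-dioxaspiro[4.5]decan-7-yl]heptadeca-2,4,6,8,10,12,14,16-octaenal | O=C/C(C)=C/C=C/C(C)=C/C=C/C=C(C)/C=C/C=C(C)/C=C/[C@H]1[C@H](C)C2(OCCO2)CCC1(C)C | intermediate
22 | (4S,5S,6S,5′S,6′S)-4′,4′-ethylenedioxy-4-(triethylsilyloxy)-5,6,5′,6′-tetrahydro-β,β-carotene (all-E) | CC(/C=C/C=C(C)/C=C/[C@H]1[C@H](C)[C@@H](O[Si](CC)(CC)CC)CCC1(C)C)=C\C=C\C=C(C)\C=C\C=C(C)\C=C\[C@H]1[C@H](C)C2(OCCO2)CCC1(C)C | intermediate
23 | (4S,5S,6S,5′S,6′S)-4-hydroxy-5,6,5′,6′-tetrahydro-β,β-caroten-4′-one (CNP0107241.1, all-E) | CC(/C=C/C=C(C)/C=C/[C@H]1[C@H](C)[C@@H](O)CCC1(C)C)=C\C=C\C=C(C)\C=C\C=C(C)\C=C\[C@H]1[C@H](C)C(=O)CCC1(C)C | target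

## Step count and least certain steps

Total: 16 steps. Longest linear sequence: 14 steps (steps 1–8, 10–13, 15, 16).

**Step 5 (key step).** The Breslow intermediate may fail to add to the hindered, twisted trisubstituted acceptor in the endo geometry, so that aldol or benzoin self-condensation of the aldehyde takes over. Protonation of the ester enolate by an external proton source would lower the enantiomeric purity at C6.
Fallback with known chemistry, from 9 back to 10: the C4–C5 bond is closed by a radical instead of an anion.
- Irradiation (390 nm) of 9 with (n-Bu4N)4W10O32 in MeCN abstracts the formyl hydrogen. The nucleophilic acyl radical adds 6-endo to C5, since attack at C6 would meet a fully substituted carbon and give an unstabilized radical. Back hydrogen transfer to the C6 radical gives racemic methyl 2,2,6-trimethyl-5-oxocyclohexane-1-carboxylate F1 as a mixture of C5 epimers.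
- Ketalization of F1 with (1R,2R)-1,2-diphenylethane-1,2-diol under the equilibrating conditions of step 6 converges C5. It gives two diastereomeric trans ketals: methyl (2R,3R,6S,7S)-6,8,8-trimethyl-2,3-diphenyl-1,4-dioxaspiro[4.5]decane-7-carboxylate F2 and methyl (2R,3R,6R,7R)-6,8,8-trimethyl-2,3-diphenyl-1,4-dioxaspiro[4.5]decane-7-carboxylate F3, to be separated by crystallization or chromatography.
- Hydrolysis of F2 (aqueous HCl, THF) returns to the route at 10. The price is half of the material.

**Step 2.** Conjugate addition of the amide base to the crotonate, or a sluggish rearrangement onto the dimethyl-substituted terminus, would cut the supply of 6. The conjugative isomerization of step 3 depends on the same material.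
Fallback, from 1 back to 8:
- Johnson–Claisen rearrangement of 1 with trimethyl orthoacetate (propionic acid cat., 140 °C) gives methyl 3,3-dimethylpent-4-enoate F4.
- Aldol addition of its lithium enolate (LiN(i-Pr)2, THF, −78 °C) to acetaldehyde gives methyl 2-(1-hydroxyethyl)-3,3-dimethylpent-4-enoate F5.
- Mesylation (MsCl, Et3N) to methyl 3,3-dimethyl-2-[1-(methylsulfonyloxy)ethyl]pent-4-enoate F6 and elimination with DBU rejoin the route at 8.

**Step 11.** Poor facial selectivity of the hydride would give a mixture of C4 epimers.
Fallback, from 16 back to 17: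
- The bulky LiBH(s-Bu)3 (THF, −78 °C) attacks from the equatorial side and gives the axial alcohol (1R,2S,3S)-2,4,4-trimethyl-3-{[(1-phenyl-1H-tetrazol-5-yl)sulfanyl]methyl}cyclohexan-1-ol F7.
- Mitsunobu esterification with 4-nitrobenzoic acid (PPh3, DIAD) inverts C4 to (1S,2S,3S)-2,4,4-trimethyl-3-{[(1-phenyl-1H-tetrazol-5-yl)sulfanyl]methyl}cyclohexyl 4-nitrobenzoate F8.
- Methanolysis (K2CO3, MeOH) gives 17.

**Step 14 (and, for geometry, step 15).** Double olefination of the symmetric dialdehyde and incomplete E selectivity with a conjugated aldehyde are the likely failures.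
Fallback, from 12 back to 21: the sulfone is replaced by a phosphorus ylide and the geometry is set thermodynamically.
- Iodination of 12 (I2, PPh3, imidazole) gives (6S,7S)-7-(iodomethyl)-6,8,8-trimethyl-1,4-dioxaspiro[4.5]decane F9.
- Heating with PPh3 in MeCN gives {[(6S,7S)-6,8,8-trimethyl-1,4-dioxaspiro[4.5]decan-7-yl]methyl}triphenylphosphonium iodide F10.
- Wittig reaction of its ylide (NaN(SiMe3)2, THF) with excess 20 gives the mono-olefin as a Z/E mixture at C7′=C8′. Iodine-catalysed equilibration (cat. I2, hexane/CH2Cl2, daylight) should bring it to the all-E aldehyde 21.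

**Step 16.** Acid-induced E/Z drift of the polyene, or enolization at C5′ during a slow ketal cleavage, would spoil the last step.
Fallback, from 22 back to 23: the two groups are removed one after the other under near-neutral conditions.
- Bu4NF in THF cleaves the silyl ether and gives (4S,5S,6S,5′S,6′S)-4′,4′-ethylenedioxy-5,6,5′,6′-tetrahydro-β,β-caroten-4-ol F11.
- Ketal exchange with acetone catalysed by In(OTf)3 at rt then releases the ketone of 23.

## Further compounds

F1 | step 5 | methyl 2,2,6-trimethyl-5-oxocyclohexane-1-carboxylate (racemic, mixture of C5 epimers) | COC(=O)C1C(C)C(=O)CCC1(C)C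
F2 | step 5 | methyl (2R,3R,6S,7S)-6,8,8-trimethyl-2,3-diphenyl-1,4-dioxaspiro[4.5]decane-7-carboxylate | COC(=O)[C@H]1[C@H](C)C2(O[C@H](c3ccccc3)[C@@H](c3ccccc3)O2)CCC1(C)C
F3 | step 5 | methyl (2R,3R,6R,7R)-6,8,8-trimethyl-2,3-diphenyl-1,4-dioxaspiro[4.5]decane-7-carboxylate | COC(=O)[C@@H]1[C@@H](C)C2(O[C@H](c3ccccc3)[C@@H](c3ccccc3)O2)CCC1(C)C
F4 | step 2 | methyl 3,3-dimethylpent-4-enoate | COC(=O)CC(C)(C)C=C
F5 | step 2 | methyl 2-(1-hydroxyethyl)-3,3-dimethylpent-4-enoate (racemic diastereomer mixture) | COC(=O)C(C(C)O)C(C)(C)C=C
F6 | step 2 | methyl 3,3-dimethyl-2-[1-(methylsulfonyloxy)ethyl]pent-4-enoate (racemic diastereomer mixture) | COC(=O)C(C(C)OS(C)(=O)=O)C(C)(C)C=C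
F7 | step 11 | (1R,2S,3S)-2,4,4-trimethyl-3-{[(1-phenyl-1H-tetrazol-5-yl)sulfanyl]methyl}cyclohexan-1-ol | c1ccccc1-n1nnnc1SC[C@H]1[C@H](C)[C@H](O)CCC1(C)C
F8 | step 11 | (1S,2S,3S)-2,4,4-trimethyl-3-{[(1-phenyl-1H-tetrazol-5-yl)sulfanyl]methyl}cyclohexyl 4-nitrobenzoate | c1ccccc1-n1nnnc1SC[C@H]1[C@H](C)[C@@H](OC(=O)c2ccc(cc2)[N+](=O)[O-])CCC1(C)C
F9 | step 14 | (6S,7S)-7-(iodomethyl)-6,8,8-trimethyl-1,4-dioxaspiro[4.5]decane | IC[C@H]1[C@H](C)C2(OCCO2)CCC1(C)C
F10 | step 14 | {[(6S,7S)-6,8,8-trimethyl-1,4-dioxaspiro[4.5]decan-7-yl]methyl}triphenylphosphonium iodide | [I-].c1ccccc1[P+](c1ccccc1)(c1ccccc1)C[C@H]1[C@H](C)C2(OCCO2)CCC1(C)C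
F11 | step 16 | (4S,5S,6S,5′S,6′S)-4′,4′-ethylenedioxy-5,6,5′,6′-tetrahydro-β,β-caroten-4-ol (all-E) | CC(/C=C/C=C(C)/C=C/[C@H]1[C@H](C)[C@@H](O)CCC1(C)C)=C\C=C\C=C(C)\C=C\C=C(C)\C=C\[C@H]1[C@H](C)C2(OCCO2)CCC1(C)C
A1 | alternative 1 | 4,4-dimethylcyclohex-2-en-1-one | O=C1C=CC(C)(C)CC1
A2 | alternative 1 | 9-[(1E,3E)-5-(tert-butyldimethylsilyloxy)-3-methylpenta-1,3-dien-1-yl]-9-borabicyclo[3.3.1]nonane | CC(C)(C)[Si](C)(C)OC/C=C(C)/C=C/B1C2CCCC1CCC2
A3 | alternative 1 | (2S,3S)-3-[(1E,3E)-5-(tert-butyldimethylsilyloxy)-3-methylpenta-1,3-dien-1-yl]-2,4,4-trimethylcyclohexan-1-one | CC(C)(C)[Si](C)(C)OC/C=C(C)/C=C/[C@H]1[C@H](C)C(=O)CCC1(C)C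
A4 | alternative 2 | tert-butyl(dimethyl){[(1E,3S,4S)-3,7-dimethyl-1-(phenylsulfonyl)octa-1,7-dien-4-yl]oxy}silane | C=C(C)CC[C@H](O[Si](C)(C)C(C)(C)C)[C@@H](C)/C=C/S(=O)(=O)c1ccccc1
A5 | alternative 2 | tert-butyl(dimethyl){[(1S,2S,3S)-2,4,4-trimethyl-3-[(phenylsulfonyl)methyl]cyclohexyl]oxy}silane | O=S(=O)(c1ccccc1)C[C@H]1[C@H](C)[C@@H](O[Si](C)(C)C(C)(C)C)CCC1(C)C
A6 | alternative 3 | (Z)-6-(tert-butyldimethylsilyloxy)-3,3-dimethyloct-6-enal | O=CCC(C)(C)CC/C(O[Si](C)(C)C(C)(C)C)=C/C
A7 | alternative 3 | (1S,6S)-2,2,6-trimethyl-5-oxocyclohexane-1-carbaldehyde | O=C[C@H]1[C@H](C)C(=O)CCC1(C)C
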